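Target read in germacrane numbering (ring C1–C10, lactone C12(=O)–O on C6, C11 on C7): 8α-angeloyloxy-2α-hydroxy-1β,10β:4α,5β-diepoxygermacr-11(13)-en-12,6α-olide.
Enabling feature: the C1–C10 bond lies in both the oxirane and the ten-membered ring, the oxirane is cis (C2 and C9 on the same side) and its neighbour C2 bears OH. It is therefore the OH-directed epoxide of a ring (Z)-C1=C10 allylic alcohol, the olefin geometry that ring-closing metathesis favours in a ten-membered ring.
Cuts (retro order): O8–acyl; C11=C13; oxirane O on C1/C10; C1=C10 (ring); C8–C9; C6–C7 with lactone C12–O6; oxirane O on C4/C5; C5–C6 and C4–C15; C3–C4.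
Forward order: acyclic C1–C6 epoxy aldehyde, then the γ-lactone (C6/C7), then the C8 carbinol with C9–C10, then the ten-membered ring, then methylene and angelate, and the 1,10-oxirane last.
Stereochemistry: C2 from (R)-2-vinyloxirane; C4/C5 from Sharpless epoxidation; C6/C7 from an oxazolidinone syn-aldol; C8 from a pinene-derived methallylborane; C1/C10 from the Z-olefin and delivery by C2–OH.

Key step: step 11

Assumption: (R)-2-vinyloxirane (the hydrolytic-kinetic-resolution product of butadiene monoepoxide) is taken as a purchasable building block.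

Step 1
Reactants: 1 (R)-2-vinyloxirane; 2 lithium acetylide ethylenediamine complex
Product: 3 (S)-hex-1-en-5-yn-3-ol
Conditions: LiC≡CH·H2N(CH2)2NH2, DMSO, 0 °C → rt; H2O
Reagents that add atoms: none
Why: SN2 opening of a terminal epoxide by acetylide at the unhindered CH2 (no copper, so no SN2′ path), which leaves the C–O stereocentre of 1 untouched as the future C2.

Step 2
Reactants: 3 (S)-hex-1-en-5-yn-3-ol
Product: 4 (S)-3-(tert-butyldimethylsilyloxy)hex-1-en-5-yne
Conditions: TBSCl, imidazole, DMF, rt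
Reagents that add atoms: tert-butyldimethylsilyl chloride, CC(C)(C)[Si](C)(C)Cl
Why: Standard silylation of a secondary alcohol, which blocks O2 until the C8 ester is in place; no stereocentre is formed.

Step 3
Reactants: 4 (S)-3-(tert-butyldimethylsilyloxy)hex-1-en-5-yne
Product: 6 (2E,5S)-5-(tert-butyldimethylsilyloxy)-3-methylhepta-2,6-dien-1-ol, via alkenylalane 5 (not isolated)
Conditions: AlMe3 (2.5 equiv), Cp2ZrCl2 (0.25 equiv), CH2Cl2, 0 °C → rt; then n-BuLi, THF, −78 °C; (CH2O)n, −78 °C → rt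
Reagents that add atoms: trimethylaluminium, C[Al](C)C; paraformaldehyde (as formaldehyde), C=O
Why: Negishi carboalumination adds methyl and aluminium syn across the terminal alkyne (methyl to the internal carbon) and the alanate is hydroxymethylated with retention, so the E-trisubstituted C4=C5 olefin carrying C15 and C6 results while the isolated vinyl group stays inert.

Step 4
Reactants: 6 (2E,5S)-5-(tert-butyldimethylsilyloxy)-3-methylhepta-2,6-dien-1-ol
Product: 7 [(2R,3R)-3-[(2S)-2-(tert-butyldimethylsilyloxy)but-3-en-1-yl]-3-methyloxiran-2-yl]methanol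
Conditions: Ti(OiPr)4 (cat.), D-(−)-diethyl tartrate, t-BuOOH, 4 Å MS, CH2Cl2, −20 °C
Reagents that add atoms: tert-butyl hydroperoxide, CC(C)(C)OO
Why: Sharpless asymmetric epoxidation acts only on the free allylic alcohol, and the D-(−)-tartrate ligand delivers oxygen to the face that gives the (2R,3R)-epoxy alcohol (the mirror image of the outcome with the L-(+)-ligand on the analogous E-3-methyl allylic alcohols), setting C4 and C5 under reagent control.

Step 5
Reactants: 7 [(2R,3R)-3-[(2S)-2-(tert-butyldimethylsilyloxy)but-3-en-1-yl]-3-methyloxiran-2-yl]methanol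
Product: 8 (2S,3R)-3-[(2S)-2-(tert-butyldimethylsilyloxy)but-3-en-1-yl]-3-methyloxirane-2-carbaldehyde
Conditions: PhI(OAc)2, TEMPO (cat.), CH2Cl2, rt
Reagents that add atoms: none
Why: Oxoammonium (TEMPO) oxidation of a primary alcohol stops at the aldehyde under neutral conditions that spare epoxide, silyl ether and olefin; the oxirane carbon next to the carbonyl cannot epimerise.

Step 6
Reactants: 9 (S)-4-benzyloxazolidin-2-one; 10 methyl 4-chloro-4-oxobutanoate
Product: 11 methyl 4-[(4S)-4-benzyl-2-oxooxazolidin-3-yl]-4-oxobutanoate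
Conditions: n-BuLi, THF, −78 °C; then 10, −78 → 0 °C
Reagents that add atoms: none
Why: N-acylation of the lithiated oxazolidinone by an acid chloride; no stereocentre is formed.

Step 7
Reactants: 11 methyl 4-[(4S)-4-benzyl-2-oxooxazolidin-3-yl]-4-oxobutanoate; 8 (2S,3R)-3-[(2S)-2-(tert-butyldimethylsilyloxy)but-3-en-1-yl]-3-methyloxirane-2-carbaldehyde
Product: 13 (4S)-4-benzyl-3-[(2S,3S)-2-{(2R,3R)-3-[(2S)-2-(tert-butyldimethylsilyloxy)but-3-en-1-yl]-3-methyloxiran-2-yl}-5-oxooxolane-3-carbonyl]oxazolidin-2-one, via syn-aldol adduct 12 (not isolated)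
Conditions: 11, Bu2BOTf, i-Pr2NEt, CH2Cl2, −78 → 0 °C; 8, −78 → 0 °C; pH 7 buffer, MeOH, H2O2; then PPTS (cat.), toluene, 50 °C
Reagents that add atoms: none
Why: Evans syn-aldol, in which the Z-boron enolate of the imide (the ester is not enolised) reacts through a chair transition state with the benzyl group shielding one face, so the auxiliary sets C7 and C6 (syn) over the aldehyde's own bias, and the γ-hydroxy ester then lactonises under mild acid to the trans-γ-lactone.

Step 8
Reactants: 13 (4S)-4-benzyl-3-[(2S,3S)-2-{(2R,3R)-3-[(2S)-2-(tert-butyldimethylsilyloxy)but-3-en-1-yl]-3-methyloxiran-2-yl}-5-oxooxolane-3-carbonyl]oxazolidin-2-one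
Product: 14 S-ethyl (2S,3S)-2-{(2R,3R)-3-[(2S)-2-(tert-butyldimethylsilyloxy)but-3-en-1-yl]-3-methyloxiran-2-yl}-5-oxooxolane-3-carbothioate
Conditions: EtSH, n-BuLi, THF, 0 °C, short reaction time
Reagents that add atoms: ethanethiol, CCS
Why: Thiolate transacylation cleaves the exocyclic imide carbonyl selectively (the auxiliary is recovered), the hindered trisubstituted epoxide should survive a short exposure at 0 °C, and C7 prefers the trans arrangement even if it equilibrates.

Step 9
Reactants: 14 S-ethyl (2S,3S)-2-{(2R,3R)-3-[(2S)-2-(tert-butyldimethylsilyloxy)but-3-en-1-yl]-3-methyloxiran-2-yl}-5-oxooxolane-3-carbothioate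
Product: 15 (2S,3S)-2-{(2R,3R)-3-[(2S)-2-(tert-butyldimethylsilyloxy)but-3-en-1-yl]-3-methyloxiran-2-yl}-5-oxooxolane-3-carbaldehyde
Conditions: Et3SiH, 10% Pd/C, acetone, rt
Reagents that add atoms: none
Why: Fukuyama reduction, a palladium-catalysed hydrosilane reduction of a thioester that stops at the aldehyde and tolerates lactone, epoxide and silyl ether.

Step 10
Reactants: 15 (2S,3S)-2-{(2R,3R)-3-[(2S)-2-(tert-butyldimethylsilyloxy)but-3-en-1-yl]-3-methyloxiran-2-yl}-5-oxooxolane-3-carbaldehyde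
Product: 16 (4R,5S)-4-[(1S)-1-hydroxy-3-methylbut-3-en-1-yl]-5-{(2R,3R)-3-[(2S)-2-(tert-butyldimethylsilyloxy)but-3-en-1-yl]-3-methyloxiran-2-yl}oxolan-2-one
Conditions: (−)-Ipc2B(CH2C(CH3)=CH2), Et2O, −78 °C; then H2O2, pH 7 buffer, 0 °C
Reagents that add atoms: (−)-B-(2-methylallyl)diisopinocampheylborane (from (+)-α-pinene), CC(=C)CB([C@@H]1C[C@@H]2C[C@H]([C@H]1C)C2(C)C)[C@@H]1C[C@@H]2C[C@H]([C@H]1C)C2(C)C
Why: Brown allylboration through a chair transition state under reagent control sets C8 as the S carbinol (the sense in which this borane gives S alcohols from aldehydes whose substituent outranks the allyl carbon) and installs the 1,1-disubstituted C10 olefin at the same time.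

Step 11
Reactants: 16 (4R,5S)-4-[(1S)-1-hydroxy-3-methylbut-3-en-1-yl]-5-{(2R,3R)-3-[(2S)-2-(tert-butyldimethylsilyloxy)but-3-en-1-yl]-3-methyloxiran-2-yl}oxolan-2-one
Product: 17 2α-(tert-butyldimethylsilyloxy)-4α,5β-epoxy-8α-hydroxy-13-norgermacr-1(10)Z-en-12,6α-olide (2S,4R,5R,6S,7R,8S)
Conditions: second-generation Grubbs catalyst (10 mol %), toluene (1 mM), 80 °C, Ar sparge
Reagents that add atoms: none
Why: Ring-closing metathesis: the ruthenium alkylidene loads on the monosubstituted C1 vinyl group, and [2+2] cycloaddition with the 1,1-disubstituted C10 olefin followed by cycloreversion expels ethylene and leaves C1=C10. The closest known reaction type is medium-ring metathesis giving trisubstituted cis-cycloalkenes. The ten-membered carbocycle is closed with both new sp2 carbons inside the ring; the trans-fused γ-lactone at C6–C7 and the trans-4,5-epoxide act as rigid turn elements that bring C1 and C10 together, and high dilution suppresses oligomers. No stereocentre is formed; the selectivity needed is Z over E (C2 and C9 on the same side), which a ten-membered ring should favour kinetically and, under the reversible conditions of this catalyst, thermodynamically. Chemoselectivity is secured because the two terminal olefins are the only ones present, which is why the lactone is still unmethylenated at this stage. The Z geometry is what the last step turns into the cis-1β,10β-oxirane.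

Step 12
Reactants: 17 2α-(tert-butyldimethylsilyloxy)-4α,5β-epoxy-8α-hydroxy-13-norgermacr-1(10)Z-en-12,6α-olide
Product: 20 2α-(tert-butyldimethylsilyloxy)-4α,5β-epoxy-8α-hydroxygermacra-1(10)Z,11(13)-dien-12,6α-olide (2S,4R,5R,6S,7R,8S), via Mannich base 18 (not isolated), via trimethylammonium iodide 19 (not isolated)
Conditions: LDA (2.5 equiv), THF, −78 °C; CH2=NMe2+ I−, −78 °C → rt; then MeI, MeOH, rt; then aq NaHCO3, EtOAc, rt
Reagents that add atoms: Eschenmoser's salt (N,N-dimethylmethyleneiminium iodide), C=[N+](C)C.[I-]; iodomethane, CI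
Why: Mannich reaction of the lactone enolate (formed beside the C8 alkoxide, which stays unreactive at −78 °C) with Eschenmoser's salt, then quaternisation and E1cB loss of trimethylamine, is the standard α-methylenation; the C11 centre formed anti to C8 is destroyed in the elimination, and the step follows the metathesis so that C11=C13 cannot act as an olefin partner.

Step 13
Reactants: 20 2α-(tert-butyldimethylsilyloxy)-4α,5β-epoxy-8α-hydroxygermacra-1(10)Z,11(13)-dien-12,6α-olide; 21 angelic acid ((Z)-2-methylbut-2-enoic acid)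
Product: 22 8α-angeloyloxy-2α-(tert-butyldimethylsilyloxy)-4α,5β-epoxygermacra-1(10)Z,11(13)-dien-12,6α-olide (2S,4R,5R,6S,7R,8S)
Conditions: 21, 2,4,6-Cl3C6H2COCl, Et3N, toluene, rt; then 20, 80 °C
Reagents that add atoms: none
Why: Yamaguchi esterification through the mixed 2,4,6-trichlorobenzoic anhydride, run without a nucleophilic catalyst, acylates the only free hydroxyl (O8) and should keep the Z geometry of the angelate.

Step 14
Reactants: 22 8α-angeloyloxy-2α-(tert-butyldimethylsilyloxy)-4α,5β-epoxygermacra-1(10)Z,11(13)-dien-12,6α-olide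
Product: 23 8α-angeloyloxy-4α,5β-epoxy-2α-hydroxygermacra-1(10)Z,11(13)-dien-12,6α-olide (2S,4R,5R,6S,7R,8S)
Conditions: HF·pyridine, pyridine, THF, 0 °C → rt
Reagents that add atoms: none
Why: Fluoride cleavage of the silyl ether under buffered conditions that should spare the epoxide, both esters and the Michael acceptor; no stereocentre is touched.

Step 15
Reactants: 23 8α-angeloyloxy-4α,5β-epoxy-2α-hydroxygermacra-1(10)Z,11(13)-dien-12,6α-olide
Product: 24 8α-angeloyloxy-2α-hydroxy-1β,10β:4α,5β-diepoxygermacr-11(13)-en-12,6α-olide (1R,2S,4R,5R,6S,7R,8S,10S), the target CNP0388761.1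
Conditions: mCPBA, NaHCO3, CH2Cl2, 0 °C
Reagents that add atoms: 3-chloroperoxybenzoic acid, OOC(=O)c1cccc(Cl)c1
Why: Hydroxyl-directed (Henbest) peracid epoxidation: with C9 cis to C2, A(1,3) strain holds H-2 in the olefin plane, the hydrogen-bonded peracid delivers oxygen to the face syn to O2 (also the peripheral face, since C3 lies on the other side), so C1 (R) and C10 (S) are set by C2 and by the Z geometry as the cis-1β,10β-oxirane, while the two enoate olefins are too electron-poor to react.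

Compound list
1 | (R)-2-vinyloxirane | C=C[C@@H]1CO1 | starting material
2 | lithium acetylide ethylenediamine complex | [Li]C#C.NCCN | starting material
3 | (S)-hex-1-en-5-yn-3-ol | C=C[C@@H](O)CC#C | intermediate
4 | (S)-3-(tert-butyldimethylsilyloxy)hex-1-en-5-yne | C=C[C@@H](O[Si](C)(C)C(C)(C)C)CC#C | intermediate
5 | alkenylalane: dimethyl[(1E,4S)-4-(tert-butyldimethylsilyloxy)-2-methylhexa-1,5-dien-1-yl]alane | C=C[C@@H](O[Si](C)(C)C(C)(C)C)C/C(C)=C/[Al](C)C | intermediate
6 | (2E,5S)-5-(tert-butyldimethylsilyloxy)-3-methylhepta-2,6-dien-1-ol | C=C[C@@H](O[Si](C)(C)C(C)(C)C)C/C(C)=C/CO | intermediate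
7 | [(2R,3R)-3-[(2S)-2-(tert-butyldimethylsilyloxy)but-3-en-1-yl]-3-methyloxiran-2-yl]methanol | C=C[C@@H](O[Si](C)(C)C(C)(C)C)C[C@@]1(C)O[C@@H]1CO | intermediate
8 | (2S,3R)-3-[(2S)-2-(tert-butyldimethylsilyloxy)but-3-en-1-yl]-3-methyloxirane-2-carbaldehyde | C=C[C@@H](O[Si](C)(C)C(C)(C)C)C[C@@]1(C)O[C@@H]1C=O | intermediate
9 | (S)-4-benzyloxazolidin-2-one | O=C1N[C@@H](Cc2ccccc2)CO1 | starting material
10 | methyl 4-chloro-4-oxobutanoate | COC(=O)CCC(Cl)=O | starting material
11 | methyl 4-[(4S)-4-benzyl-2-oxooxazolidin-3-yl]-4-oxobutanoate | COC(=O)CCC(=O)N1[C@@H](Cc2ccccc2)COC1=O | intermediate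
12 | syn-aldol adduct: methyl (3S)-4-[(4S)-4-benzyl-2-oxooxazolidin-3-yl]-3-[(S)-hydroxy{(2R,3R)-3-[(2S)-2-(tert-butyldimethylsilyloxy)but-3-en-1-yl]-3-methyloxiran-2-yl}methyl]-4-oxobutanoate | COC(=O)C[C@H](C(=O)N1[C@@H](Cc2ccccc2)COC1=O)[C@H](O)[C@H]1O[C@]1(C)C[C@H](O[Si](C)(C)C(C)(C)C)C=C | intermediate
13 | (4S)-4-benzyl-3-[(2S,3S)-2-{(2R,3R)-3-[(2S)-2-(tert-butyldimethylsilyloxy)but-3-en-1-yl]-3-methyloxiran-2-yl}-5-oxooxolane-3-carbonyl]oxazolidin-2-one | O=C1C[C@H](C(=O)N2[C@@H](Cc3ccccc3)COC2=O)[C@H](O1)[C@H]1O[C@]1(C)C[C@H](O[Si](C)(C)C(C)(C)C)C=C | intermediate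
14 | S-ethyl (2S,3S)-2-{(2R,3R)-3-[(2S)-2-(tert-butyldimethylsilyloxy)but-3-en-1-yl]-3-methyloxiran-2-yl}-5-oxooxolane-3-carbothioate | O=C1C[C@H](C(=O)SCC)[C@H](O1)[C@H]1O[C@]1(C)C[C@H](O[Si](C)(C)C(C)(C)C)C=C | intermediate
15 | (2S,3S)-2-{(2R,3R)-3-[(2S)-2-(tert-butyldimethylsilyloxy)but-3-en-1-yl]-3-methyloxiran-2-yl}-5-oxooxolane-3-carbaldehyde | O=C1C[C@H](C=O)[C@H](O1)[C@H]1O[C@]1(C)C[C@H](O[Si](C)(C)C(C)(C)C)C=C | intermediate
16 | (4R,5S)-4-[(1S)-1-hydroxy-3-methylbut-3-en-1-yl]-5-{(2R,3R)-3-[(2S)-2-(tert-butyldimethylsilyloxy)but-3-en-1-yl]-3-methyloxiran-2-yl}oxolan-2-one | O=C1C[C@H]([C@@H](O)CC(C)=C)[C@H](O1)[C@H]1O[C@]1(C)C[C@H](O[Si](C)(C)C(C)(C)C)C=C | intermediate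
17 | 2α-(tert-butyldimethylsilyloxy)-4α,5β-epoxy-8α-hydroxy-13-norgermacr-1(10)Z-en-12,6α-olide (2S,4R,5R,6S,7R,8S) | C1C(=O)O[C@H]2[C@H]1[C@@H](O)C/C(C)=C\[C@@H](O[Si](C)(C)C(C)(C)C)C[C@@]1(C)O[C@H]21 | intermediate
18 | Mannich base: (11R)-13-(dimethylamino)-2α-(tert-butyldimethylsilyloxy)-4α,5β-epoxy-8α-hydroxygermacr-1(10)Z-en-12,6α-olide | CN(C)C[C@@H]1C(=O)O[C@H]2[C@H]1[C@@H](O)C/C(C)=C\[C@@H](O[Si](C)(C)C(C)(C)C)C[C@@]1(C)O[C@H]21 | intermediate
19 | trimethylammonium iodide: N-methyl quaternary salt of 18 | C[N+](C)(C)C[C@@H]1C(=O)O[C@H]2[C@H]1[C@@H](O)C/C(C)=C\[C@@H](O[Si](C)(C)C(C)(C)C)C[C@@]1(C)O[C@H]21.[I-] | intermediate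
20 | 2α-(tert-butyldimethylsilyloxy)-4α,5β-epoxy-8α-hydroxygermacra-1(10)Z,11(13)-dien-12,6α-olide | C=C1C(=O)O[C@H]2[C@H]1[C@@H](O)C/C(C)=C\[C@@H](O[Si](C)(C)C(C)(C)C)C[C@@]1(C)O[C@H]21 | intermediate
21 | angelic acid ((Z)-2-methylbut-2-enoic acid) | C/C=C(/C)C(=O)O | starting material
22 | 8α-angeloyloxy-2α-(tert-butyldimethylsilyloxy)-4α,5β-epoxygermacra-1(10)Z,11(13)-dien-12,6α-olide | C=C1C(=O)O[C@H]2[C@H]1[C@@H](OC(=O)/C(C)=C\C)C/C(C)=C\[C@@H](O[Si](C)(C)C(C)(C)C)C[C@@]1(C)O[C@H]21 | intermediate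
23 | 8α-angeloyloxy-4α,5β-epoxy-2α-hydroxygermacra-1(10)Z,11(13)-dien-12,6α-olide | C=C1C(=O)O[C@H]2[C@H]1[C@@H](OC(=O)/C(C)=C\C)C/C(C)=C\[C@@H](O)C[C@@]1(C)O[C@H]21 | intermediate
24 | 8α-angeloyloxy-2α-hydroxy-1β,10β:4α,5β-diepoxygermacr-11(13)-en-12,6α-olide (1R,2S,4R,5R,6S,7R,8S,10S; CNP0388761.1) | C=C1C(=O)O[C@H]2[C@H]1[C@@H](OC(=O)/C(C)=C\C)C[C@]1(C)O[C@@H]1[C@@H](O)C[C@@]1(C)O[C@H]21 | target

Total step count: 15
Longest linear sequence: 14 (steps 1–5 and 7–15; step 6 is the one-step side branch)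

Three steps most likely to fail

Highest risk is step 11 (ring closure). What may go wrong: oligomerisation outpacing the slow closure onto a 1,1-disubstituted olefin, or erosion of Z over E selectivity at the trisubstituted ring olefin. The fallback for step 11 sets out from 16 and comes back to the route at 17; it forms the same C1–C10 bond by carbonyl coupling instead of metathesis. The C8 hydroxyl of 16 is capped with Et3SiCl and imidazole to give bis-silyl ether F1. Ozonolysis (O3, CH2Cl2, −78 °C; then Me2S) turns both terminal olefins into carbonyls and gives keto aldehyde F2, with the aldehyde at C1 and the methyl ketone at C10. SmI2 in THF at high dilution should join the two carbonyl carbons in a ketyl pinacol cyclisation to cis-1,10-diol F3; either cis-diol serves and one is drawn. Thiocarbonyldiimidazole converts the diol into cyclic thiocarbonate F4. Corey–Winter fragmentation in its mild variant with 1,3-dimethyl-2-phenyl-1,3,2-diazaphospholidine at 40 °C is a stereospecific syn-elimination and should give Z-olefin F5, the 8-O-triethylsilyl ether of 17. PPTS in methanol removes the triethylsilyl group and returns 17.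

Second is step 15 (final epoxidation). What may go wrong: poor facial selectivity if the macrocycle holds the C2 hydroxyl away from the reacting olefin face, or oxidation at other sites. The fallback for step 15 sets out from 22 and comes back at 24; it replaces substrate direction by catalyst control. Shi epoxidation of 22 with a fructose-derived chiral ketone and KHSO5 (buffered MeCN/dimethoxymethane/H2O, 0 °C; the enantiomer of the ketone chosen for the β-face of C1=C10) should give epoxy silyl ether F8. HF·pyridine then releases 24.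

Third is step 7 (aldol on the epoxy aldehyde). What may go wrong: Lewis-acid opening of the α,β-epoxy aldehyde by the boron reagent, or a mismatched pairing of aldehyde and auxiliary that lowers the facial selectivity. The fallback for step 7 sets out from 6 and comes back at 12; it moves the epoxidation behind the aldol. MnO2 in CH2Cl2 oxidises 6 to enal F6. The same boron aldol with 11 should give syn-aldol allylic alcohol F7. Peracid epoxidation (mCPBA, NaHCO3, CH2Cl2, 0 °C) directed by the C6 hydroxyl under A(1,3) control, C15 being cis to C6, should place the oxirane oxygen syn to O6 and give 12, which lactonises to 13 as in step 7.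

Further compounds
F1 | step 11 | bis-silyl ether: 8-O-triethylsilyl ether of 16 | O=C1C[C@H]([C@@H](O[Si](CC)(CC)CC)CC(C)=C)[C@H](O1)[C@H]1O[C@]1(C)C[C@H](O[Si](C)(C)C(C)(C)C)C=C
F2 | step 11 | keto aldehyde: 1,10-seco compound with C1 aldehyde and C10 methyl ketone (8-O-triethylsilyl and 2-O-tert-butyldimethylsilyl) | O=C1C[C@H]([C@@H](O[Si](CC)(CC)CC)CC(C)=O)[C@H](O1)[C@H]1O[C@]1(C)C[C@H](O[Si](C)(C)C(C)(C)C)C=O
F3 | step 11 | cis-1,10-diol of the ten-membered ring (1β,10β-diol drawn; 8-O-triethylsilyl and 2-O-tert-butyldimethylsilyl) | C1C(=O)O[C@H]2[C@H]1[C@@H](O[Si](CC)(CC)CC)C[C@](C)(O)[C@H](O)[C@@H](O[Si](C)(C)C(C)(C)C)C[C@@]1(C)O[C@H]21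
F4 | step 11 | cyclic thiocarbonate: 1,10-thiocarbonate of F3 | C1C(=O)O[C@H]2[C@H]1[C@@H](O[Si](CC)(CC)CC)C[C@]3(C)OC(=S)O[C@@H]3[C@@H](O[Si](C)(C)C(C)(C)C)C[C@@]1(C)O[C@H]21
F5 | step 11 | Z-olefin: 8-O-triethylsilyl ether of 17 | C1C(=O)O[C@H]2[C@H]1[C@@H](O[Si](CC)(CC)CC)C/C(C)=C\[C@@H](O[Si](C)(C)C(C)(C)C)C[C@@]1(C)O[C@H]21
F6 | step 7 | enal: (2E,5S)-5-(tert-butyldimethylsilyloxy)-3-methylhepta-2,6-dienal | C=C[C@@H](O[Si](C)(C)C(C)(C)C)C/C(C)=C/C=O
F7 | step 7 | syn-aldol allylic alcohol: adduct of 11 with F6 (4,5-olefin analogue of 12) | COC(=O)C[C@H](C(=O)N1[C@@H](Cc2ccccc2)COC1=O)[C@H](O)/C=C(\C)C[C@H](O[Si](C)(C)C(C)(C)C)C=C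
F8 | step 15 | epoxy silyl ether: 2-O-tert-butyldimethylsilyl ether of 24 | C=C1C(=O)O[C@H]2[C@H]1[C@@H](OC(=O)/C(C)=C\C)C[C@]1(C)O[C@@H]1[C@@H](O[Si](C)(C)C(C)(C)C)C[C@@]1(C)O[C@H]21
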